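**Retrosynthetic overview**

1. Ring C (cyclohexene C2–C1–C10–C14–C15'–C4') is opened at C10–C14: target 22 ⇐ seco-dimer 18, in which spiro carbon C4' already bears C2 of unit 1 and a 2-bromoethyl arm (C15'–C14), and unit 1 is a 14-nor guaianolide with a skipped enone (C3=O, C2–H, C1=C10).
2. Enabling feature: C10 is the γ-carbon of the cross-conjugated enolate O–C3=C2–C1=C10 and sits cis to C4' across the C1–C2 edge of ring A, so the arm reaches C10 in a six-membered closure; the trans-fused 12,6-lactone locks ring B on one face of ring A, which steers first C10 and then C5.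
3. 18 ⇐ Mukaiyama–Michael union (C2–C4') of bromoethyl silyl enol ether 13 (from spiro-cyclopropyl ketone 8; the ylide carbon becomes C14) with 14-nor ene-dione 12 (from ozonolysis of dienone 11); the C10 oxygen leaves via the enol triflate.
4. Both halves ⇐ common enone 7 ⇐ cynaropicrin (C8 inverted by Mitsunobu reaction; conjugated methylenes parked as Me2NH adducts).
5. Ring order: rings A, B and the lactones of both units are native; a temporary cyclopropane (step 5) is opened (step 9); ring C is closed last (step 14).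

Key step: step 14

Remark (assumption): unit 1 is the cyclopentenone-bearing half (locants C1–C15), unit 2 the spiro half (primed locants); the configurations drawn at C4/C11/C11' of the amine adducts and at C2 of 14–18 are the expected ones and are all erased later (steps 13 and 14).

**Route**

Step 1
Reactants: 1 cynaropicrin
Product: 3 13-(dimethylamino)-3β,8α-dihydroxy-11βH-guaia-4(15),10(14)-dien-12,6-olide, via bis-amine adduct 2 (not isolated)
Conditions: Me2NH (2 M in THF), MeOH, 0 °C → rt; then K2CO3, MeOH, rt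
Reagents that add atoms: dimethylamine, CNC
Why: Aza-Michael addition masks the lactone methylene (C11 protonated from the β-face) and saturates the side-chain acrylate, after which transesterification removes the 8-O-acyl group.

Step 2
Reactants: 3 amino diol
Product: 4 13-(dimethylamino)-8α-hydroxy-3-oxo-11βH-guaia-4(15),10(14)-dien-12,6-olide
Conditions: MnO2, CH2Cl2, rt
Reagents that add atoms: none
Why: MnO2 oxidation is selective for the allylic 3-OH (activated by C4=C15) over the saturated 8-OH and should give the exocyclic enone without touching a stereocenter.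

Step 3
Reactants: 4 8α-hydroxy enone
Product: 6 8β-hydroxy enone (8-epimer of 4), via 8β-formate 5 (not isolated)
Conditions: HCO2H, PPh3, DIAD, THF, 0 °C → rt; then NaHCO3, MeOH/H2O, 0 °C
Reagents that add atoms: formic acid, OC=O
Why: Mitsunobu reaction (SN2 displacement by formate) inverts C8 to the 8β (8R) configuration required in both halves, and the formate is cleaved under conditions mild enough for the exocyclic enone.

Step 4
Reactants: 6 8β-hydroxy enone
Product: 7 8β-(tert-butyldimethylsilyloxy) enone (common intermediate)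
Conditions: TBSCl, imidazole, DMAP (cat.), DMF, 40 °C
Reagents that add atoms: tert-butyldimethylsilyl chloride, CC(C)(C)[Si](C)(C)Cl
Why: Standard silylation of the axial 8β-OH, which later also keeps this hydroxyl from adding to the neighbouring lactone methylene under base.

Step 5
Reactants: 7 common enone
Product: 8 spiro-cyclopropyl ketone of unit 2 (cyclopropane on C4 made of C15 and the future C14)
Conditions: Me3S(O)I, NaH, DMSO, rt; then 7, rt
Reagents that add atoms: trimethylsulfoxonium iodide, C[S+](C)(C)=O.[I-]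
Why: Corey–Chaykovsky cyclopropanation (conjugate addition of the sulfoxonium ylide to C15, then 3-exo-tet closure) brings in the carbon that becomes C14; the spiro carbon carries two equivalent CH2 groups, so no stereocenter is formed.

Step 6
Reactants: 7 common enone
Product: 9 13,15-bis(dimethylamino) ketone of unit 1 (4βH, 11βH; C10=C14 intact)
Conditions: Me2NH (2 M in THF), EtOH, 0 °C
Reagents that add atoms: dimethylamine, CNC
Why: Aza-Michael addition parks the exocyclic enone methylene as a Mannich base (C4 protonated cis to the C5–C6 bond), so that unit 1 carries no conjugate acceptor other than the one built in step 8.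

Step 7
Reactants: 9 Mannich base
Product: 11 1,10(14)-dien-3-one of unit 1, via trimethylsilyl dienol ether 10 (not isolated)
Conditions: LiN(SiMe3)2, Me3SiCl, THF, −78 °C; then Pd(OAc)2, MeCN, rt
Reagents that add atoms: none
Why: Kinetic enolisation at the less hindered C2 followed by Saegusa–Ito oxidation (β-hydride loss from C1) installs the C1=C2 double bond regioselectively.

Step 8
Reactants: 11 dienone
Product: 12 14-nor-1-ene-3,10-dione of unit 1
Conditions: CF3CO2H (2.2 equiv), O3, CH2Cl2/MeOH, −78 °C; Me2S; NaHCO3 work-up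
Reagents that add atoms: ozone, [O-][O+]=O
Why: Ozonolysis attacks the only electron-rich alkene (C10=C14; C1=C2 is a deactivated enone and the amines are ammonium salts) and excises C14, leaving a 2-ene-1,4-dione whose C2 is the sole unsubstituted acceptor carbon.

Step 9
Reactants: 8 spiro-cyclopropyl ketone
Product: 13 4-(2-bromoethyl) C3=C4 trimethylsilyl enol ether of unit 2
Conditions: Me3SiBr, ZnBr2 (5 mol %), CH2Cl2, 0 °C → rt; volatiles removed
Reagents that add atoms: bromotrimethylsilane, C[Si](C)(C)Br
Why: Silyl-halide ring opening of a cyclopropyl ketone (1,5-addition): bromide opens either of the two equivalent C4–CH2 bonds, which gives the tetrasubstituted silyl enol ether regiospecifically with C14 as a primary bromide.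

Step 10
Reactants: 13 bromoethyl silyl enol ether; 12 ene-dione
Product: 14 seco-dimer with the C2–C4' bond, as its C1=C10 trimethylsilyl enol ether
Conditions: CF3SO3H (1.0 equiv per amine), Me3SiOTf (20 mol %), CH2Cl2, −78 °C; pyridine, cold NaHCO3 work-up; used crude
Reagents that add atoms: none
Why: Mukaiyama–Michael addition of C4' to C2 of the ene-dione; C4' is attacked on the convex α-face of the cis-fused hydroazulene (ring B' lies on the β-face), which sets the quaternary centre as in the target, and silyl transfer stores the enolate regiospecifically as the C1=C10 silyl enol ether.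

Step 11
Reactants: 14 silyl enol ether
Product: 15 C1=C10 enol triflate
Conditions: PhNTf2, Bu4N[Ph3SiF2], THF, −78 °C
Reagents that add atoms: N-phenylbis(trifluoromethanesulfonimide), O=S(=O)(N(c1ccccc1)S(=O)(=O)C(F)(F)F)C(F)(F)F
Why: Fluoride releases the regiodefined C10 enolate, which should be trapped as the enol triflate at −78 °C faster than retro-Michael cleavage or alkylation by the primary bromide.

Step 12
Reactants: 15 enol triflate
Product: 16 seco-dimer with 14-nor-1(10)-en-3-one unit 1 (amine-masked, C14 bromide)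
Conditions: Pd(PPh3)4 (5 mol %), LiCl, Bu3SnH, THF, rt
Reagents that add atoms: none
Why: Palladium-catalysed reduction of the enol triflate by Bu3SnH removes the C10 oxygen and leaves the C1=C10 bond, i.e. the skipped enone needed for regiodefined enolate formation; with all conjugate acceptors masked no 1,4-reduction can compete.

Step 13
Reactants: 16 masked seco-dimer
Product: 18 seco-dimer with all three exocyclic methylenes restored, via tris-methiodide 17 (not isolated)
Conditions: MeI, MeCN, rt; then NaHCO3, CH2Cl2/H2O, 0 °C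
Reagents that add atoms: none
Why: Exhaustive N-methylation followed by bicarbonate-induced Hofmann-type (E1cB) loss of trimethylamine regenerates C4=C15, C11=C13 and C11'=C13' under conditions too weakly basic to move the C1=C10 bond.

Step 14
Reactants: 18 seco-dimer bromide
Product: 21 bis-silyl ether of the target, via hexacyclic 5α-H enone 19 (not isolated), via lithium fulvenolate 20 (not isolated)
Conditions: LiN(SiMe3)2 (1.05 equiv), THF (0.005 M), −78 → −30 °C; then LiN(SiMe3)2 (1.1 equiv), −78 °C; cannulated into AcOH/THF, −78 °C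
Reagents that add atoms: none
Why: LiN(SiMe3)2 removes the doubly activated H-2 to give the cross-conjugated lithium trienolate (O–C3=C2–C1=C10), whose γ-carbon C10 displaces bromide at C14 (SN2) to close ring C and give enone 19; the second equivalent removes the now doubly activated H-5 to give fulvene-type enolate 20, which is protonated at its central carbon C5 on inverse quench. The closest known reaction types are the intramolecular γ-alkylation of extended ketone enolates and the kinetic central-carbon protonation of cross-conjugated (pentadienyl-type) enolates as in Birch reductions. Ring C closes in a 6-(enolendo)-exo-tet mode; attack by C2 would need a cyclobutane, and O-alkylation, the only other six-membered option, is disfavoured for a lithium enolate in THF. C10 is controlled by C5: with the native 5α-H the lactone-locked chair of ring B lies on the β-face of the planar trienolate, so C14 should bond to the α-face of C10 and H-10 ends β. C5 is then controlled by the new C10 centre and the lactone: in 20 the same chair hangs on the α-face, so the proton should enter C5 from the open β-face (anti to C7, staggered to the C6 substituents), which inverts C5 to the required 5β-H under kinetic control. The step needs C10- over O-alkylation and β-face protonation without later equilibration; the pre-installed C1=C10 bond, the arm length, the acidic quench and the absence of base afterwards secure this, and both C2 epimers of 18 converge on the same trienolate.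

Step 15
Reactants: 21 bis-silyl ether
Product: 22 target (CNP0397417.1)
Conditions: HF·pyridine, THF/pyridine, 0 °C → rt
Reagents that add atoms: none
Why: Desilylation under acidic, non-nucleophilic conditions frees both 8β-hydroxyls without enolising the doubly activated C5–H or adding to the methylene lactones.

**Compound list**

1 | cynaropicrin | C=C1[C@@H](O)C[C@H]2C(=C)C[C@H](OC(=O)C(=C)CO)[C@H]3C(=C)C(=O)O[C@@H]3[C@@H]12 | starting material
2 | bis-dimethylamine adduct of cynaropicrin (13-NMe2, 11βH; side chain aminated) | C=C1[C@@H](O)C[C@H]2C(=C)C[C@H](OC(=O)C(CO)CN(C)C)[C@H]3[C@H](CN(C)C)C(=O)O[C@@H]3[C@@H]12 | intermediate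
3 | 13-(dimethylamino)-3β,8α-dihydroxy-11βH-guaia-4(15),10(14)-dien-12,6-olide | C=C1[C@@H](O)C[C@H]2C(=C)C[C@H](O)[C@H]3[C@H](CN(C)C)C(=O)O[C@@H]3[C@@H]12 | intermediate
4 | 13-(dimethylamino)-8α-hydroxy-3-oxo-11βH-guaia-4(15),10(14)-dien-12,6-olide | C=C1C(=O)C[C@H]2C(=C)C[C@H](O)[C@H]3[C@H](CN(C)C)C(=O)O[C@@H]3[C@@H]12 | intermediate
5 | 8β-formate of the C8-inverted enone | C=C1C(=O)C[C@H]2C(=C)C[C@@H](OC=O)[C@H]3[C@H](CN(C)C)C(=O)O[C@@H]3[C@@H]12 | intermediate
6 | 13-(dimethylamino)-8β-hydroxy-3-oxo-11βH-guaia-4(15),10(14)-dien-12,6-olide | C=C1C(=O)C[C@H]2C(=C)C[C@@H](O)[C@H]3[C@H](CN(C)C)C(=O)O[C@@H]3[C@@H]12 | intermediate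
7 | 8β-TBS ether of 6 (common enone) | C=C1C(=O)C[C@H]2C(=C)C[C@@H](O[Si](C)(C)C(C)(C)C)[C@H]3[C@H](CN(C)C)C(=O)O[C@@H]3[C@@H]12 | intermediate
8 | spiro-cyclopropyl ketone of unit 2 (cyclopropane on C4) | O=C1C[C@H]2C(=C)C[C@@H](O[Si](C)(C)C(C)(C)C)[C@H]3[C@H](CN(C)C)C(=O)O[C@@H]3[C@H]2C14CC4 | intermediate
9 | 13,15-bis(dimethylamino)-3-oxo-4βH,11βH-guai-10(14)-en-12,6-olide 8β-TBS ether | CN(C)C[C@@H]1C(=O)C[C@H]2C(=C)C[C@@H](O[Si](C)(C)C(C)(C)C)[C@H]3[C@H](CN(C)C)C(=O)O[C@@H]3[C@@H]12 | intermediate
10 | C2=C3 trimethylsilyl dienol ether of 9 | CN(C)C[C@@H]1C(O[Si](C)(C)C)=C[C@H]2C(=C)C[C@@H](O[Si](C)(C)C(C)(C)C)[C@H]3[C@H](CN(C)C)C(=O)O[C@@H]3[C@@H]12 | intermediate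
11 | 1,10(14)-dien-3-one of unit 1 (amine-masked) | CN(C)C[C@@H]1C(=O)C=C2C(=C)C[C@@H](O[Si](C)(C)C(C)(C)C)[C@H]3[C@H](CN(C)C)C(=O)O[C@@H]3[C@@H]12 | intermediate
12 | 14-nor-1-ene-3,10-dione of unit 1 (amine-masked) | CN(C)C[C@@H]1C(=O)C=C2C(=O)C[C@@H](O[Si](C)(C)C(C)(C)C)[C@H]3[C@H](CN(C)C)C(=O)O[C@@H]3[C@@H]12 | intermediate
13 | 4-(2-bromoethyl) C3=C4 trimethylsilyl enol ether of unit 2 | C[Si](C)(C)OC=1C[C@H]2C(=C)C[C@@H](O[Si](C)(C)C(C)(C)C)[C@H]3[C@H](CN(C)C)C(=O)O[C@@H]3[C@H]2C=1CCBr | intermediate
14 | seco-dimer (C2–C4' bond), C1=C10 trimethylsilyl enol ether | CN(C)C[C@@H]1C(=O)[C@H]([C@]4(CCBr)C(=O)C[C@H]5C(=C)C[C@@H](O[Si](C)(C)C(C)(C)C)[C@H]6[C@H](CN(C)C)C(=O)O[C@@H]6[C@@H]45)C2=C(O[Si](C)(C)C)C[C@@H](O[Si](C)(C)C(C)(C)C)[C@H]3[C@H](CN(C)C)C(=O)O[C@@H]3[C@@H]12 | intermediate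
15 | seco-dimer, C1=C10 enol triflate | CN(C)C[C@@H]1C(=O)[C@H]([C@]4(CCBr)C(=O)C[C@H]5C(=C)C[C@@H](O[Si](C)(C)C(C)(C)C)[C@H]6[C@H](CN(C)C)C(=O)O[C@@H]6[C@@H]45)C2=C(OS(=O)(=O)C(F)(F)F)C[C@@H](O[Si](C)(C)C(C)(C)C)[C@H]3[C@H](CN(C)C)C(=O)O[C@@H]3[C@@H]12 | intermediate
16 | seco-dimer, 14-nor-1(10)-en-3-one unit 1, amine-masked | CN(C)C[C@@H]1C(=O)[C@H]([C@]4(CCBr)C(=O)C[C@H]5C(=C)C[C@@H](O[Si](C)(C)C(C)(C)C)[C@H]6[C@H](CN(C)C)C(=O)O[C@@H]6[C@@H]45)C2=CC[C@@H](O[Si](C)(C)C(C)(C)C)[C@H]3[C@H](CN(C)C)C(=O)O[C@@H]3[C@@H]12 | intermediate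
17 | tris(trimethylammonium) triiodide of 16 | C[N+](C)(C)C[C@@H]1C(=O)[C@H]([C@]4(CCBr)C(=O)C[C@H]5C(=C)C[C@@H](O[Si](C)(C)C(C)(C)C)[C@H]6[C@H](C[N+](C)(C)C)C(=O)O[C@@H]6[C@@H]45)C2=CC[C@@H](O[Si](C)(C)C(C)(C)C)[C@H]3[C@H](C[N+](C)(C)C)C(=O)O[C@@H]3[C@@H]12.[I-].[I-].[I-] | intermediate
18 | seco-dimer bromide with C4=C15, C11=C13 and C11'=C13' restored (key-step substrate) | C=C1C(=O)[C@H]([C@]4(CCBr)C(=O)C[C@H]5C(=C)C[C@@H](O[Si](C)(C)C(C)(C)C)[C@H]6C(=C)C(=O)O[C@@H]6[C@@H]45)C2=CC[C@@H](O[Si](C)(C)C(C)(C)C)[C@H]3C(=C)C(=O)O[C@@H]3[C@@H]12 | intermediate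
19 | hexacyclic enone, 5α-H, 10β-H, bis-TBS | C=C1C(=O)C2=C3[C@H](CC[C@]24C(=O)C[C@H]2C(=C)C[C@@H](O[Si](C)(C)C(C)(C)C)[C@H]5C(=C)C(=O)O[C@@H]5[C@H]24)C[C@@H](O[Si](C)(C)C(C)(C)C)[C@H]2C(=C)C(=O)O[C@@H]2[C@@H]13 | intermediate
20 | lithium fulvene-type enolate (C5 deprotonated) | C=C1C([O-])=C2C=3[C@H](CC[C@]24C(=O)C[C@H]2C(=C)C[C@@H](O[Si](C)(C)C(C)(C)C)[C@H]5C(=C)C(=O)O[C@@H]5[C@H]24)C[C@@H](O[Si](C)(C)C(C)(C)C)[C@H]2C(=C)C(=O)O[C@@H]2C1=3.[Li+] | intermediate
21 | bis-TBS ether of the target (5β-H) | C=C1C(=O)C2=C3[C@H](CC[C@]24C(=O)C[C@H]2C(=C)C[C@@H](O[Si](C)(C)C(C)(C)C)[C@H]5C(=C)C(=O)O[C@@H]5[C@H]24)C[C@@H](O[Si](C)(C)C(C)(C)C)[C@H]2C(=C)C(=O)O[C@@H]2[C@H]13 | intermediate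
22 | CNP0397417.1 | C=C1C(=O)C2=C3[C@H](CC[C@]24C(=O)C[C@H]2C(=C)C[C@@H](O)[C@H]5C(=C)C(=O)O[C@@H]5[C@H]24)C[C@@H](O)[C@H]2C(=C)C(=O)O[C@@H]2[C@H]13 | target

**Step count and risks**

Total step count: 15. Longest linear sequence: 13 steps (steps 1–4, 6–8, 10–15).

Step 14. What may go wrong: erosion of β-face selectivity in the kinetic protonation at C5, or proton-transfer equilibration back towards the 5α-H epimer during the quench; O-alkylation of the trienolate is a second failure mode. The fallback replaces substrate-controlled by reagent-controlled protonation. It sets out from 18, which is cyclised with one equivalent of LiN(SiMe3)2 only and quenched, so that hexacyclic 5α-H enone 19 is isolated. Compound 19 is converted with Me3SiOTf/Et3N (CH2Cl2, −78 °C) into silyl trienol ether F1. F1 is protonated with the Lewis-acid-assisted chiral Brønsted acid SnCl4·BINOL (toluene, −78 °C; both antipodes of BINOL are tried and the one matched to β-face delivery is kept). This should give 21, where the route is rejoined before step 15.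

Step 10. What may go wrong: no C–C bond formation between the tetrasubstituted enol ether carbon and the hindered ene-dione (steric congestion at the vicinal quaternary/tertiary centres), with protodesilylation of 13 taking over. The fallback is a radical instead of a polar union. It sets out from 13, which is brominated with N-bromosuccinimide (amine as its trifluoroacetate salt, THF, −78 °C) to tertiary α-bromo ketone F2. Ene-dione 12 is reductively silylated (Zn, Me3SiCl, THF) to 1,4-bis(trimethylsilyloxy)diene F3. Visible-light photoredox coupling of F2 with F3 (Ir(ppy)3, blue light, MeCN) should let the electrophilic C4' radical add to C2 of the electron-rich diene; oxidation and desilylation of the adduct radical return the C3 ketone. The route is rejoined at 14.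

Step 11. What may go wrong: retro-Michael fragmentation of the free C10 enolate (back to 12 and cyclopropane 8), or its five-membered C1-alkylation by the bromide, before triflation. The fallback avoids the enolate. It sets out from 14, which is hydrolysed (citric acid, THF/H2O) to triketone F4. The C10 ketone of F4, the least hindered of the three, is O-triflated with Tf2O and 2,6-di-tert-butyl-4-methylpyridine (amines as triflate salts, CH2Cl2, 0 °C) towards the more substituted enol triflate. The route is rejoined at 15.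

Further compounds
F1 | step 14 | trimethylsilyl trienol ether of 19 (O-silylated form of 20) | C=C1C(O[Si](C)(C)C)=C2C=3[C@H](CC[C@]24C(=O)C[C@H]2C(=C)C[C@@H](O[Si](C)(C)C(C)(C)C)[C@H]5C(=C)C(=O)O[C@@H]5[C@H]24)C[C@@H](O[Si](C)(C)C(C)(C)C)[C@H]2C(=C)C(=O)O[C@@H]2C1=3
F2 | step 10 | 4-bromo-4-(2-bromoethyl) ketone of unit 2 (C4 epimers) | O=C1C[C@H]2C(=C)C[C@@H](O[Si](C)(C)C(C)(C)C)[C@H]3[C@H](CN(C)C)C(=O)O[C@@H]3[C@H]2C1(Br)CCBr
F3 | step 10 | 3,10-bis(trimethylsilyloxy)-2,1(10)-diene of unit 1 | CN(C)C[C@@H]1C(O[Si](C)(C)C)=CC2=C(O[Si](C)(C)C)C[C@@H](O[Si](C)(C)C(C)(C)C)[C@H]3[C@H](CN(C)C)C(=O)O[C@@H]3[C@@H]12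
F4 | step 11 | seco-dimer triketone (C10 ketone, C1 epimers) | CN(C)C[C@@H]1C(=O)[C@H]([C@]4(CCBr)C(=O)C[C@H]5C(=C)C[C@@H](O[Si](C)(C)C(C)(C)C)[C@H]6[C@H](CN(C)C)C(=O)O[C@@H]6[C@@H]45)C2C(=O)C[C@@H](O[Si](C)(C)C(C)(C)C)[C@H]3[C@H](CN(C)C)C(=O)O[C@@H]3[C@@H]12
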